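**Strategy.** The six-membered ring of the longipinane core is disconnected at C3–C4 and C1–C11. In the cyclobutane ring C4–C5–C11–C10 these two carbons flank C5; with C5 as a ketone they are its α-carbons, and C1–C2–C3 is a three-carbon bis-electrophile. One amine-catalysed Michael–aldol annulation therefore joins methyl 3-oxocyclobutane-1-carboxylate (the precursor, an achiral commercial cyclobutanone) and acrolein, forming both bonds, the six-membered ring and the C4 and C11 stereocentres. The seven-membered ring is then built from C5 and C10 with (S)-3-hydroxy-γ-butyrolactone as the source of C6–C8 and C13 and closed by metathesis.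

Key step: step 1

**Remarks on the chemistry**
- Numbering: longipinane numbering is kept for all intermediates (C1 ketone carbon, C2, C3 with methyl C15, bridgeheads C4 and C11, cyclobutane C4–C5–C11–C10, seven-membered ring C5–C6–C7–C8–C9–C10–C11, C12 = methyl on C6, C14 = methyl on C10). The oxygen-bearing methylene on C6 is C13 in this numbering; C15 is the methyl on C3 and cannot also be the CH2O group.
- "Up" means on the face of the cyclobutane that carries the C1–C3 bridge; "down" means pointing into the sector between C5 and C10, where the C6–C9 bridge lies.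
- Assumption: the quinine-derived primary amine is taken to select the α-carbon that leads to the enantiomer drawn; if the sense proves opposite, the quinidine-derived pseudo-enantiomer is used in the same way.
- Angelic anhydride is taken as a purchased reagent.

**Route**

Step 1
Reactants: 1 methyl 3-oxocyclobutane-1-carboxylate; 2 acrolein
Product: 5 methyl (1R,2S,5R,7R)-6-oxo-2-[(triethylsilyl)oxy]bicyclo[3.1.1]heptane-7-carboxylate (silyloxy group on C1 syn to the C5 carbonyl; ester on C10 down), via Michael adduct 3 (not isolated), via bridged aldol 4 (not isolated)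
Conditions: 9-amino(9-deoxy)epi-quinine (20 mol %), PhCO2H (40 mol %), toluene, 0 °C to rt, 2 added slowly; then CH2Cl2, 2,6-lutidine, Et3SiOTf, −40 °C
Reagents that add atoms: triethylsilyl trifluoromethanesulfonate, CC[Si](CC)(CC)OS(=O)(=O)C(F)(F)F
Why: Proposed new method: the primary amine condenses with the strained cyclobutanone 1 to an enamine at one of its two enantiotopic α-carbons, which adds to acrolein (held by the protonated quinuclidine as hydrogen-bond donor) anti to the ester to give 3 and set C4; a second enamine toward C11 then attacks the tethered aldehyde to give 4, and the strained, reversible aldol is locked in the same pot as its triethylsilyl ether. The closest known reaction types are the amine-catalysed Michael–aldol α,α'-annulation of cyclohexanones with enals to bicyclo[3.3.1]nonanones and the amine-catalysed desymmetrisation of 3-substituted cyclobutanones; bridging a four-membered ketone is the new element. The six-membered ring C4–C3–C2–C1–C11–C5 closes by a 6-(enolendo)-exo-trig aldol, the chain spanning the cyclobutane 1,3-cis. C4 is controlled by the catalyst (choice of α-carbon) together with the C10 ester (approach anti to it), C11 follows because the three-carbon bridge can only close cis to the chain on C4, and the C1 carbinol (hydroxyl toward the enamine nitrogen, syn to C5) is used later as a directing group and then oxidised. The step needs mono-annulation and one enantiotopic α-carbon: the first is secured by the substrate, since both α-carbons of the product are bridgeheads and cannot form a further enamine, the second rests on the catalyst.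

Step 2
Reactants: 6 (S)-3-hydroxy-γ-butyrolactone
Product: 7 (4S)-4-[(tert-butyldimethylsilyl)oxy]oxolan-2-one
Conditions: t-BuMe2SiCl, imidazole, DMF, rt
Reagents that add atoms: tert-butyldimethylsilyl chloride, CC(C)(C)[Si](C)(C)Cl
Why: Imidazole-promoted silylation of a secondary alcohol; the C7 stereocentre comes unchanged from the chiral pool and the silyl ether later serves as a non-coordinating, face-shielding group.

Step 3
Reactants: 5 silyl ether ketone; 7 silyloxy lactone
Product: 8 tertiary alcohol from addition of the lactone α-carbon (C6) to the C5 carbonyl (epimers at C5 and C6; other centres as in 5 and 7)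
Conditions: 7, LiN(i-Pr)2, THF, −78 °C; then 5, −78 °C; AcOH quench at −78 °C
Reagents that add atoms: none
Why: Lithium enolate aldol addition to the strain-activated cyclobutanone forms the C5–C6 bond at a temperature low enough to suppress β-elimination of the silyloxy group; the two new centres are erased in steps 4 to 6, so their configuration does not matter.

Step 4
Reactants: 8 tertiary alcohol
Product: 10 α-alkylidene lactone with C5=C6 double bond (both geometries) and free C1 hydroxyl, via triethylsilyl ether 9 (not isolated)
Conditions: methyl N-(triethylammoniumsulfonyl)carbamate (Burgess reagent), toluene, 50 °C; then MeOH, pyridinium p-toluenesulfonate, rt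
Reagents that add atoms: none
Why: Burgess dehydration (syn elimination) can only run toward the acidic C6–H because the other β-hydrogens sit on bridgeheads, and buffered methanolysis then removes the triethylsilyl ether selectively over the secondary tert-butyldimethylsilyl ether.

Step 5
Reactants: 10 α-alkylidene lactone
Product: 11 saturated lactone with C5–H up and C6 down (C6 epimers)
Conditions: H2 (1 to 10 bar), [Ir(cod)(PCy3)(py)]PF6 (10 mol %), CH2Cl2, rt
Reagents that add atoms: none
Why: Hydroxyl-directed hydrogenation: the C1 hydroxyl stands 1,3-diaxial to the upper face of C5 and binds the iridium there, while the inward ester on C10 screens the lower face, so hydrogen should reach C5 from above and place C6 in the C5/C10 sector; C6 is re-set in step 6.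

Step 6
Reactants: 11 saturated lactone
Product: 12 dimethyl lactone ester (CH3 on C6 anti to the C7 silyloxy group; CH3 on C10 up and CO2Me down)
Conditions: LiN(i-Pr)2 (3.5 equiv), THF, −78 to −40 °C; MeI, DMPU, −78 to −20 °C; aq. NH4Cl
Reagents that add atoms: iodomethane, CI
Why: Double enolate alkylation: the lactone enolate should be methylated at C6 anti to the adjacent silyloxy group (1,2-induction in a five-membered ring enolate), and the C10 ester enolate from above because its lower face is blocked by the inward C6 substituent on C5, which leaves the ester (future C9) down.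

Step 7
Reactants: 12 dimethyl lactone ester
Product: 13 C1 ketone
Conditions: Dess–Martin periodinane, NaHCO3, CH2Cl2, rt
Reagents that add atoms: none
Why: Dess–Martin oxidation of the only free (secondary) alcohol; no stereocentre is touched.

Step 8
Reactants: 13 C1 ketone
Product: 15 C2=C3 enone, via trimethylsilyl enol ether 14 (not isolated)
Conditions: LiN(SiMe3)2, Me3SiCl, THF, −78 °C; then Pd(OAc)2 (1.1 equiv), MeCN, rt
Reagents that add atoms: none
Why: Saegusa–Ito dehydrogenation; the ketone can enolise only toward C2 because C11 is a bridgehead and C6 and C10 are quaternary, so one silyl enol ether and one enone should form.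

Step 9
Reactants: 15 enone
Product: 16 C3-methyl ketone (CH3 on C3 syn to C5)
Conditions: Me2CuLi (from CuI and MeLi), Et2O, −78 to −30 °C; aq. NH4Cl
Reagents that add atoms: lithium dimethylcuprate, [Li+].C[Cu-]C
Why: Cuprate conjugate addition to a bicyclo[3.1.1]heptenone, which, as with verbenone, should occur on the face away from the bridge methyl on C10, i.e. from the C5 side, setting C3.

Step 10
Reactants: 16 C3-methyl ketone
Product: 17 ethylene ketal of the C1 ketone
Conditions: Me3SiOCH2CH2OSiMe3, Me3SiOTf (5 mol %), CH2Cl2, −78 to −20 °C; pyridine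
Reagents that add atoms: 1,2-bis(trimethylsilyloxy)ethane, C[Si](C)(C)OCCO[Si](C)(C)C
Why: Noyori ketalisation works at low temperature on hindered ketones and tolerates lactone, ester and silyl ether; it masks C1 against the hydride, ylide, borane and amide-base steps that follow.

Step 11
Reactants: 17 ketal lactone ester
Product: 18 triol with C13, C8 and C9 as CH2OH
Conditions: LiAlH4, THF, 0 °C to rt
Reagents that add atoms: none
Why: Exhaustive hydride reduction opens the lactone to the C13/C8 diol and reduces the ester to the C9 carbinol; ketal and silyl ether are inert.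

Step 12
Reactants: 18 triol
Product: 19 transposed γ-lactone (C8 carbonyl bonded through oxygen to C13) with C9 aldehyde on C10
Conditions: TEMPO (20 mol %), PhI(OAc)2 (3.5 equiv), CH2Cl2, rt
Reagents that add atoms: none
Why: Oxoammonium (TEMPO) oxidation prefers the less hindered primary alcohol of the 1,4-diol, so C8 and not the neopentyl C13 should become the lactone carbonyl, and the isolated C9 carbinol is taken to the aldehyde.

Step 13
Reactants: 19 lactone aldehyde
Product: 20 lactone with vinyl group on C10
Conditions: Zn, CH2Br2, TiCl4, THF (pre-formed reagent); then 19, CH2Cl2, 0 °C to rt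
Reagents that add atoms: dibromomethane, BrCBr
Why: Takai–Lombardo methylenation is non-basic and selective for aldehydes over lactones, so the hindered aldehyde is converted without epimerising C7, which is now α to the lactone carbonyl.

Step 14
Reactants: 20 vinyl lactone
Product: 21 lactol (C8 hemiacetal, both anomers)
Conditions: i-Bu2AlH, CH2Cl2, −78 °C; aq. potassium sodium tartrate
Reagents that add atoms: none
Why: Half-reduction of a lactone, which stops at the lactol because the aluminium hemiacetal is stable at −78 °C.

Step 15
Reactants: 21 lactol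
Product: 22 diene alcohol (vinyl groups on C7 and on C10, C13 as CH2OH)
Conditions: Ph3PCH3Br, KN(SiMe3)2, THF, 0 °C; then 21, 0 °C to rt
Reagents that add atoms: methyltriphenylphosphonium bromide, C[P+](c1ccccc1)(c1ccccc1)c1ccccc1.[Br-]
Why: Wittig methylenation of the lactol through its open hydroxy-aldehyde form installs C8 as a vinyl carbon and frees the C13 hydroxyl; excess ylide keeps olefination faster than enolisation at C7.

Step 16
Reactants: 22 diene alcohol
Product: 23 tricyclic alkene with C8=C9 in the seven-membered ring
Conditions: second-generation Grubbs catalyst (H2IMes)(PCy3)Cl2Ru=CHPh (5 mol %), CH2Cl2 (0.005 M), 40 °C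
Reagents that add atoms: none
Why: Ring-closing metathesis of two vinyl groups held cis in the same sector of the cyclobutane closes the seven-membered ring as the cis alkene with loss of ethene.

Step 17
Reactants: 23 tricyclic alkene
Product: 25 C8 alcohol, 7,8-trans (C8–OH anti to the C7 silyloxy group), via C8 alkylborane 24 (not isolated)
Conditions: BH3·THF, THF, 0 °C to rt; then aq. NaOH, H2O2, 0 °C to rt
Reagents that add atoms: hydrogen peroxide, OO
Why: Hydroboration–oxidation: boron should add to C8, away from the neopentyl C9, on the face anti to the allylic silyloxy group (the same face an alkoxyborane on C13 can reach), and oxidation proceeds with retention, setting C8.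

Step 18
Reactants: 25 silyl ether ketal diol
Product: 26 8,13-bis(angeloyloxy)-7-[(tert-butyldimethylsilyl)oxy]longipinan-1-one ethylene ketal (all centres as in 25)
Conditions: LiN(SiMe3)2 (2.2 equiv), THF, −78 °C; angelic anhydride (3 equiv), −78 to 0 °C; aq. NH4Cl
Reagents that add atoms: angelic anhydride, C/C=C(/C)C(=O)OC(=O)/C(C)=C\C
Why: Acylation of lithium alkoxides by an anhydride at low temperature without a nucleophilic catalyst should esterify the primary C13 and the secondary C8 hydroxyl with retention of the Z geometry; the ketal leaves no enolisable carbonyl, and a silyl shift between O7 and O8 would be harmless because all three oxygens end with the same acyl group.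

Step 19
Reactants: 26 bis-angelate silyl ether ketal
Product: 27 (3R,4S,5S,6S,7S,8S,10R,11R)-7-hydroxy-8,13-bis[(Z)-2-methylbut-2-enoyloxy]longipinan-1-one
Conditions: 48 % aq. HF, MeCN, 0 °C to rt
Reagents that add atoms: water, O
Why: Aqueous hydrogen fluoride cleaves the hindered secondary silyl ether and hydrolyses the dioxolane in one operation, while the angelates, which isomerise under nucleophilic or basic catalysis, are left alone; the ketone has no epimerisable α-stereocentre (C11 is a bridgehead).

Step 20
Reactants: 27 hydroxy ketone bis-angelate; 28 angelic acid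
Product: 30 CNP0214984.1, (3R,4S,5S,6S,7S,8S,10R,11R)-7,8,13-tris[(Z)-2-methylbut-2-enoyloxy]longipinan-1-one, via mixed anhydride 29 (not isolated)
Conditions: 28 (excess), 2,4,6-Cl3C6H2COCl, Et3N, toluene, rt; then 27, 80 °C
Reagents that add atoms: none
Why: Yamaguchi-type acylation with the mixed anhydride in the absence of a nucleophilic catalyst should esterify the one remaining, hindered C7 hydroxyl without Z-to-E isomerisation; an acyl shift from O8 to O7 would only expose the C8 hydroxyl, which the excess reagent converts to the same product.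

**Compound list**

1 | methyl 3-oxocyclobutane-1-carboxylate | COC(=O)C1CC(=O)C1 | starting material
2 | acrolein | C=CC=O | starting material
3 | methyl (1S,2R)-3-oxo-2-(3-oxopropyl)cyclobutane-1-carboxylate | O=CCC[C@H]1C(=O)C[C@@H]1C(=O)OC | intermediate
4 | methyl (1R,2S,5R,7R)-2-hydroxy-6-oxobicyclo[3.1.1]heptane-7-carboxylate | O=C1[C@@H]2CC[C@H](O)[C@H]1[C@@H]2C(=O)OC | intermediate
5 | methyl (1R,2S,5R,7R)-6-oxo-2-[(triethylsilyl)oxy]bicyclo[3.1.1]heptane-7-carboxylate | O=C1[C@@H]2CC[C@H](O[Si](CC)(CC)CC)[C@H]1[C@@H]2C(=O)OC | intermediate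
6 | (S)-3-hydroxy-γ-butyrolactone, (4S)-4-hydroxyoxolan-2-one | O=C1C[C@H](O)CO1 | starting material
7 | (4S)-4-[(tert-butyldimethylsilyl)oxy]oxolan-2-one | O=C1C[C@H](O[Si](C)(C)C(C)(C)C)CO1 | intermediate
8 | aldol adduct: C5 tertiary alcohol bearing the lactone α-carbon C6 (epimers at C5 and C6) | O=C1OC[C@@H](O[Si](C)(C)C(C)(C)C)C1C2(O)[C@@H]3CC[C@H](O[Si](CC)(CC)CC)[C@H]2[C@@H]3C(=O)OC | intermediate
9 | α-alkylidene lactone, C1 triethylsilyl ether (C5=C6, both geometries) | O=C1OC[C@@H](O[Si](C)(C)C(C)(C)C)C1=C2[C@@H]3CC[C@H](O[Si](CC)(CC)CC)[C@H]2[C@@H]3C(=O)OC | intermediate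
10 | α-alkylidene lactone, free C1 hydroxyl (C5=C6, both geometries) | O=C1OC[C@@H](O[Si](C)(C)C(C)(C)C)C1=C2[C@@H]3CC[C@H](O)[C@H]2[C@@H]3C(=O)OC | intermediate
11 | saturated lactone, C5–H up, C6 epimers | O=C1OC[C@@H](O[Si](C)(C)C(C)(C)C)C1[C@H]2[C@@H]3CC[C@H](O)[C@H]2[C@@H]3C(=O)OC | intermediate
12 | dimethyl lactone ester (C6 and C10 quaternary) | O=C1OC[C@@H](O[Si](C)(C)C(C)(C)C)[C@@]1(C)[C@H]2[C@@H]3CC[C@H](O)[C@H]2[C@]3(C)C(=O)OC | intermediate
13 | C1 ketone | O=C1OC[C@@H](O[Si](C)(C)C(C)(C)C)[C@@]1(C)[C@H]2[C@@H]3CCC(=O)[C@H]2[C@]3(C)C(=O)OC | intermediate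
14 | trimethylsilyl enol ether (C1=C2) | O=C1OC[C@@H](O[Si](C)(C)C(C)(C)C)[C@@]1(C)[C@H]2[C@@H]3CC=C(O[Si](C)(C)C)[C@H]2[C@]3(C)C(=O)OC | intermediate
15 | C2=C3 enone | O=C1OC[C@@H](O[Si](C)(C)C(C)(C)C)[C@@]1(C)[C@H]2[C@@H]3C=CC(=O)[C@H]2[C@]3(C)C(=O)OC | intermediate
16 | C3-methyl ketone | O=C1OC[C@@H](O[Si](C)(C)C(C)(C)C)[C@@]1(C)[C@H]2[C@@H]3[C@H](C)CC(=O)[C@H]2[C@]3(C)C(=O)OC | intermediate
17 | C1 ethylene ketal | O=C1OC[C@@H](O[Si](C)(C)C(C)(C)C)[C@@]1(C)[C@H]2[C@@H]3[C@H](C)CC4(OCCO4)[C@H]2[C@]3(C)C(=O)OC | intermediate
18 | triol (C13, C8, C9 carbinols) | OC[C@@](C)([C@H](O[Si](C)(C)C(C)(C)C)CO)[C@H]1[C@@H]2[C@H](C)CC3(OCCO3)[C@H]1[C@]2(C)CO | intermediate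
19 | transposed lactone (C8 carbonyl) with C9 aldehyde | O=C1OC[C@](C)([C@H]2[C@@H]3[C@H](C)CC4(OCCO4)[C@H]2[C@]3(C)C=O)[C@@H]1O[Si](C)(C)C(C)(C)C | intermediate
20 | transposed lactone with vinyl group on C10 | O=C1OC[C@](C)([C@H]2[C@@H]3[C@H](C)CC4(OCCO4)[C@H]2[C@]3(C)C=C)[C@@H]1O[Si](C)(C)C(C)(C)C | intermediate
21 | lactol (C8 hemiacetal, anomers) | OC1OC[C@](C)([C@H]2[C@@H]3[C@H](C)CC4(OCCO4)[C@H]2[C@]3(C)C=C)[C@@H]1O[Si](C)(C)C(C)(C)C | intermediate
22 | diene alcohol | OC[C@@](C)([C@H](O[Si](C)(C)C(C)(C)C)C=C)[C@H]1[C@@H]2[C@H](C)CC3(OCCO3)[C@H]1[C@]2(C)C=C | intermediate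
23 | tricyclic alkene (C8=C9) | OC[C@]1(C)[C@H]2[C@@H]3[C@H](C)CC4(OCCO4)[C@H]2[C@]3(C)C=C[C@H]1O[Si](C)(C)C(C)(C)C | intermediate
24 | C8 alkylborane (drawn as the monoalkylborane) | OC[C@]1(C)[C@H]2[C@@H]3[C@H](C)CC4(OCCO4)[C@H]2[C@]3(C)C[C@H](B)[C@H]1O[Si](C)(C)C(C)(C)C | intermediate
25 | C8 alcohol, 7,8-trans, C7 silyl ether, C1 ketal | OC[C@]1(C)[C@H]2[C@@H]3[C@H](C)CC4(OCCO4)[C@H]2[C@]3(C)C[C@H](O)[C@H]1O[Si](C)(C)C(C)(C)C | intermediate
26 | 8,13-bis(angeloyloxy)-7-[(tert-butyldimethylsilyl)oxy]longipinan-1-one ethylene ketal | C/C=C(/C)C(=O)OC[C@]1(C)[C@H]2[C@@H]3[C@H](C)CC4(OCCO4)[C@H]2[C@]3(C)C[C@H](OC(=O)/C(C)=C\C)[C@H]1O[Si](C)(C)C(C)(C)C | intermediate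
27 | (3R,4S,5S,6S,7S,8S,10R,11R)-7-hydroxy-8,13-bis[(Z)-2-methylbut-2-enoyloxy]longipinan-1-one | C/C=C(/C)C(=O)OC[C@]1(C)[C@H]2[C@@H]3[C@H](C)CC(=O)[C@H]2[C@]3(C)C[C@H](OC(=O)/C(C)=C\C)[C@H]1O | intermediate
28 | angelic acid, (Z)-2-methylbut-2-enoic acid | C/C=C(/C)C(=O)O | starting material
29 | angelic 2,4,6-trichlorobenzoic anhydride | C/C=C(/C)C(=O)OC(=O)c1c(Cl)cc(Cl)cc1Cl | intermediate
30 | CNP0214984.1, 7,8,13-tris(angeloyloxy)longipinan-1-one | C/C=C(/C)C(=O)OC[C@]1(C)[C@H]2[C@@H]3[C@H](C)CC(=O)[C@H]2[C@]3(C)C[C@H](OC(=O)/C(C)=C\C)[C@H]1OC(=O)/C(C)=C\C | target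

**Step count and risk**

Total step count: 20. Longest linear sequence: 19 (steps 1 and 3 to 20; step 2 is the only off-line step).

Steps most likely to fail:

1. Step 1 (Proposed new method). What may go wrong: deactivation of the primary amine by acrolein (aza-Michael addition, stable imine), weak discrimination between the two enantiotopic α-carbons, or the strained bridging aldol reverting before it is silylated. Fallback with known reaction types, setting out from 1 and returning at 5: enantioselective deprotonation of 1 with the C2-symmetric chiral amide LiN[CH(CH3)Ph]2 (enantiomer chosen for the 1S product) and in situ Me3SiCl gives the silyl enol ether methyl (1S)-3-[(trimethylsilyl)oxy]cyclobut-2-ene-1-carboxylate F1. Mukaiyama–Michael addition of F1 to acrolein (Sc(OTf)3 catalysis, approach anti to the ester) gives keto-aldehyde 3, which is isolated in this variant. Pyrrolidine/AcOH-mediated intramolecular enamine aldol closure then gives 4, which is silylated as in step 1 to 5.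

2. Step 5. What may go wrong: slow hydrogen uptake by the tetrasubstituted, conjugated alkene, or competing binding of the iridium to the ester or lactone carbonyl, so that hydrogen is delivered to the lower face of C5. Fallback, setting out from 10 and returning at 11: stoichiometric conjugate reduction with the copper hydride [(Ph3P)CuH]6 in wet benzene. Hydride is transferred to C5 by steric approach control from the upper face, since the inward C10 ester screens the lower one, and the copper enolate is protonated at C6, whose configuration is irrelevant. No new compound is made.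

3. Step 20. What may go wrong: Z-to-E isomerisation of the angeloyl units under prolonged heating, and incomplete acylation of the hindered C7 hydroxyl. Fallback, setting out from 25 and returning at 30: Bu4NF in THF removes the silyl ether to give the ketal triol 7,8,13-trihydroxylongipinan-1-one ethylene ketal F2. Its trialkoxide, formed with LiN(SiMe3)2 at −78 °C (possible because the ketal has no enolisable carbonyl), is acylated cold with angelic anhydride to the tris-angelate ketal 7,8,13-tris(angeloyloxy)longipinan-1-one ethylene ketal F3. Pyridinium p-toluenesulfonate in wet acetone then unmasks the C1 ketone to give 30.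

Further compounds
F1 | step 1 | methyl (1S)-3-[(trimethylsilyl)oxy]cyclobut-2-ene-1-carboxylate | COC(=O)[C@H]1CC(O[Si](C)(C)C)=C1
F0 | step 5 | none | none
F2 | step 20 | 7,8,13-trihydroxylongipinan-1-one ethylene ketal | OC[C@]1(C)[C@H]2[C@@H]3[C@H](C)CC4(OCCO4)[C@H]2[C@]3(C)C[C@H](O)[C@H]1O
F3 | step 20 | 7,8,13-tris(angeloyloxy)longipinan-1-one ethylene ketal | C/C=C(/C)C(=O)OC[C@]1(C)[C@H]2[C@@H]3[C@H](C)CC4(OCCO4)[C@H]2[C@]3(C)C[C@H](OC(=O)/C(C)=C\C)[C@H]1OC(=O)/C(C)=C\C
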